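**Retrosynthetic overview**
1. Target 20 ⇐ 17: the C9 CH2OH comes from a vinyl group (ozonolysis, reduction), and both acetates are cleaved in the same pot.
2. 17 ⇐ 6 + 16: the C7–C8 bond is made by radical C–H allylation. A thiyl radical abstracts H from the O–CH2 of allyl aryl ether 16, a chiral Cr catalyst traps the α-aryloxyallyl radical, and anti-selective addition to aldehyde 6 sets C7 and C8 together.
3. 6 ⇐ vanillin 5 ⇐ guaiacol 2 + glyoxylic acid 3 ⇐ catechol 1.
4. 16 ⇐ 15 ⇐ syringyl alcohol 13 + allyl bromide 14; 13 ⇐ 2,6-dimethoxyphenol 11 + formaldehyde 12 ⇐ 1,3-dimethoxybenzene 8 ⇐ resorcinol 7.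
5. Rings: none is formed. Both benzene rings are bought (1 and 7) and only substituted.

Assumption: compound numbers follow the order of first appearance in the forward steps; the overview uses the same numbers.
Assumption: which antipode of the chromium ligand gives the (1R,2S) adduct is fixed by one screening run (both antipodes are available).

**Route**

Step 1
Reactants: 1 catechol (benzene-1,2-diol)
Product: 2 guaiacol (2-methoxyphenol)
Conditions: MeI (1.0 equiv), K2CO3 (1.0 equiv), acetone, reflux
Reagents that add atoms: iodomethane CI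
Why: Williamson mono-O-methylation of one of two equivalent phenols with one equivalent of MeI; veratrole and unreacted catechol are removed by base extraction and distillation.

Step 2
Reactants: 2 guaiacol; 3 glyoxylic acid
Product: 5 vanillin (4-hydroxy-3-methoxybenzaldehyde), via 4-hydroxy-3-methoxymandelic acid 4 (not isolated)
Conditions: NaOH, H2O, 30 °C; then CuSO4 (cat.), O2, NaOH, 95 °C; H2SO4 work-up
Reagents that add atoms: none
Why: The phenoxide attacks glyoxylate para to O− (electrophilic aromatic hydroxyalkylation), and Cu-catalysed aerobic oxidative decarboxylation of the mandelic acid gives the aldehyde (the industrial guaiacol-to-vanillin sequence).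

Step 3
Reactants: 5 vanillin
Product: 6 4-formyl-2-methoxyphenyl acetate
Conditions: Ac2O, pyridine, DMAP (cat.), CH2Cl2, rt
Reagents that add atoms: acetic anhydride CC(=O)OC(C)=O
Why: O-acylation of the phenol removes the O–H that would quench thiyl radicals and organochromium in step 9 and makes ring A less prone to ozone attack in step 10.

Step 4
Reactants: 7 resorcinol (benzene-1,3-diol)
Product: 8 1,3-dimethoxybenzene
Conditions: MeI (2.5 equiv), K2CO3, acetone, reflux
Reagents that add atoms: iodomethane CI
Why: Double Williamson O-methylation.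

Step 5
Reactants: 8 1,3-dimethoxybenzene
Product: 11 2,6-dimethoxyphenol, via 2-lithio-1,3-dimethoxybenzene 9 (not isolated), via lithium aryltrimethoxyborate 10 (not isolated)
Conditions: n-BuLi, THF, 0 °C to rt; B(OMe)3, −78 °C to rt; AcOH, 30% H2O2, 0 °C to rt
Reagents that add atoms: hydrogen peroxide OO (phenol oxygen of 11); n-butyllithium [Li]CCCC (Li of 9 and 10 only); trimethyl borate COB(OC)OC (boron unit of 10 only)
Why: Directed ortho-metalation occurs at C2 between the two methoxy groups, and borylation followed by oxidative C–B to C–O migration gives the phenol.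

Step 6
Reactants: 11 2,6-dimethoxyphenol; 12 formaldehyde
Product: 13 syringyl alcohol (4-(hydroxymethyl)-2,6-dimethoxyphenol)
Conditions: 37% aq CH2O (excess), NaOH (1.1 equiv), H2O, rt, 3 d, N2; AcOH to pH 6–7 at 0 °C
Reagents that add atoms: none
Why: Lederer–Manasse hydroxymethylation; with both ortho positions blocked the phenoxide attacks formaldehyde only at the para carbon.

Step 7
Reactants: 13 syringyl alcohol; 14 allyl bromide
Product: 15 [3,5-dimethoxy-4-(prop-2-en-1-yloxy)phenyl]methanol
Conditions: K2CO3, acetone, 40 °C
Reagents that add atoms: none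
Why: Williamson etherification; carbonate deprotonates only the phenol (pKa about 10), not the benzylic alcohol, so O-allylation is selective.

Step 8
Reactants: 15 [3,5-dimethoxy-4-(prop-2-en-1-yloxy)phenyl]methanol
Product: 16 [3,5-dimethoxy-4-(prop-2-en-1-yloxy)phenyl]methyl acetate
Conditions: Ac2O, pyridine, DMAP (cat.), CH2Cl2, rt
Reagents that add atoms: acetic anhydride CC(=O)OC(C)=O
Why: Acetylation removes the O–H and makes the benzylic C–H stronger and less hydridic, so the allylic O–CH2 is the only site for hydrogen abstraction in step 9.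

Step 9
Reactants: 6 4-formyl-2-methoxyphenyl acetate (1.5 equiv); 16 [3,5-dimethoxy-4-(prop-2-en-1-yloxy)phenyl]methyl acetate
Product: 17 (1R,2S)-1-(4-acetoxy-3-methoxyphenyl)-2-[4-(acetoxymethyl)-2,6-dimethoxyphenoxy]but-3-en-1-ol
Conditions: CrCl2 (10 mol %), chiral indane-fused bis(oxazoline) ligand (12 mol %), [Ir(dF(CF3)ppy)2(dtbbpy)]PF6 (2 mol %), i-Pr3SiSH (10 mol %), 2,4,6-collidine (10 mol %), CH2Cl2, 450 nm LED, rt
Reagents that add atoms: none
Why: Proposed new method: photoexcited Ir(III) oxidises the silanethiolate to an electrophilic thiyl radical that abstracts the weakest, most hydridic C–H of 16 (the allylic O–CH2; the acetoxy-bearing benzylic CH2 and the OMe groups are stronger and polarity-mismatched), ligated Cr(II) (regenerated by Ir(II)) traps the α-aryloxyallyl radical as an (E)-γ-aryloxyallyl-Cr(III) species that adds through its oxygen-bearing carbon to the aldehyde of 6 in a closed chair transition state, which gives the anti (erythro) C7–OH/C8–OAr relationship while the ligand directs attack to the Si face of the aldehyde (7R, hence 8S), and protonation of the Cr alkoxide by the thiol closes both cycles without stoichiometric reagents; the closest known reaction types are photoredox/chromium dual-catalytic allylation of aldehydes with allylic C–H partners (asymmetric versions with Cr–bis(oxazoline) catalysts included) and the anti-selective addition of Takai γ-alkoxyallylchromium reagents (radical–polar crossover of the Nozaki–Hiyama–Kishi type).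

Step 10
Reactants: 17 (1R,2S)-1-(4-acetoxy-3-methoxyphenyl)-2-[4-(acetoxymethyl)-2,6-dimethoxyphenoxy]but-3-en-1-ol
Product: 20 (1R,2S)-1-(4-hydroxy-3-methoxyphenyl)-2-[4-(hydroxymethyl)-2,6-dimethoxyphenoxy]propane-1,3-diol, via ozonide 18 (not isolated), via diacetate diol 19 (not isolated)
Conditions: O3, CH2Cl2, −78 °C (Sudan Red 7B end point); MeOH, NaBH4, −78 to 0 °C; K2CO3, MeOH, rt; NH4Cl work-up (pH 6–7)
Reagents that add atoms: ozone [O-][O+]=O
Why: Ozonolysis of the terminal alkene with borohydride reduction of the ozonide turns the vinyl group into the C9 CH2OH without touching C7 or C8, and carbonate-catalysed transesterification (Zemplén-type) then removes the aryl and benzylic acetates under conditions too mild to epimerise the benzylic carbinol.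

**Compound list**
1 | catechol | Oc1ccccc1O | starting material
2 | guaiacol | COc1ccccc1O | intermediate
3 | glyoxylic acid | O=CC(=O)O | starting material
4 | 4-hydroxy-3-methoxymandelic acid (racemic) | COc1cc(C(O)C(=O)O)ccc1O | intermediate
5 | vanillin | COc1cc(C=O)ccc1O | intermediate
6 | 4-formyl-2-methoxyphenyl acetate | COc1cc(C=O)ccc1OC(C)=O | intermediate
7 | resorcinol | Oc1cccc(O)c1 | starting material
8 | 1,3-dimethoxybenzene | COc1cccc(OC)c1 | intermediate
9 | 2-lithio-1,3-dimethoxybenzene | COc1cccc(OC)c1[Li] | intermediate
10 | lithium (2,6-dimethoxyphenyl)trimethoxyborate | [Li+].COc1cccc(OC)c1[B-](OC)(OC)OC | intermediate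
11 | 2,6-dimethoxyphenol | COc1cccc(OC)c1O | intermediate
12 | formaldehyde | C=O | starting material
13 | syringyl alcohol, 4-(hydroxymethyl)-2,6-dimethoxyphenol | COc1cc(CO)cc(OC)c1O | intermediate
14 | allyl bromide | C=CCBr | starting material
15 | [3,5-dimethoxy-4-(prop-2-en-1-yloxy)phenyl]methanol | COc1cc(CO)cc(OC)c1OCC=C | intermediate
16 | [3,5-dimethoxy-4-(prop-2-en-1-yloxy)phenyl]methyl acetate | COc1cc(COC(C)=O)cc(OC)c1OCC=C | intermediate
17 | (1R,2S)-1-(4-acetoxy-3-methoxyphenyl)-2-[4-(acetoxymethyl)-2,6-dimethoxyphenoxy]but-3-en-1-ol | COc1cc([C@@H](O)[C@H](C=C)Oc2c(OC)cc(COC(C)=O)cc2OC)ccc1OC(C)=O | intermediate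
18 | secondary ozonide of 17 (1,2,4-trioxolane in place of the vinyl group; C7/C8 configuration of 17 kept, trioxolane carbon as epimer mixture) | COc1cc([C@@H](O)[C@H](C3OCOO3)Oc2c(OC)cc(COC(C)=O)cc2OC)ccc1OC(C)=O | intermediate
19 | (1R,2S)-1-(4-acetoxy-3-methoxyphenyl)-2-[4-(acetoxymethyl)-2,6-dimethoxyphenoxy]propane-1,3-diol | COc1cc([C@@H](O)[C@H](CO)Oc2c(OC)cc(COC(C)=O)cc2OC)ccc1OC(C)=O | intermediate
20 | (1R,2S)-1-(4-hydroxy-3-methoxyphenyl)-2-[4-(hydroxymethyl)-2,6-dimethoxyphenoxy]propane-1,3-diol (erythro) | COc1cc([C@@H](O)[C@H](CO)Oc2c(OC)cc(CO)cc2OC)ccc1O | target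

**Step count**
Total steps: 10.
Longest linear sequence: 7 steps (7 → 8 → 11 → 13 → 15 → 16 → 17 → 20; steps 4 to 10).

**Steps most likely to fail, with fallbacks**

Step 9. The C–H allylation is new for allyl aryl ethers. The enantioselectivity and the anti:syn ratio are unproven, and the doubly activated C8–H of the product could be re-abstracted. The fallback gives up catalytic enantiocontrol and keeps only the diastereocontrol of the chromium chair transition state. It sets out from 6 and 16. The same photoredox/thiol C–H allylation is run with an achiral catalyst (CrCl2 with 4,4'-di-tert-butyl-2,2'-bipyridine) to give the racemic anti adduct F1. This is resolved by preparative chiral SFC; the (1S,2R)-enantiomer F2 is discarded, and the (1R,2S)-enantiomer is 17, where the route is rejoined.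

Step 10. Ozone may attack the trialkoxy ring, and the transient α-aryloxy-β-hydroxy aldehyde can epimerise at C8 or undergo retro-aldol cleavage in basic borohydride. The fallback replaces ozone by a two-stage glycol cleavage and sets out from 17. Dihydroxylation with OsO4 (cat.) and NMO in acetone/water gives the diol F3. Cleavage with NaIO4 in THF/water gives the aldehyde F4, which is reduced at once with NaBH4 at −20 °C to the diacetate diol 19. There the route is rejoined, and K2CO3 in MeOH gives 20 as before.

Step 6. Syringyl alcohol condenses readily to diarylmethanes through its quinone methide, so the hydroxymethylation may give low yields. The fallback brings in the para carbon at the aldehyde level and sets out from 11. Duff formylation (hexamethylenetetramine, TFA, reflux, then aqueous acid) gives syringaldehyde F5. Allylation with 14 and K2CO3 in DMF gives 4-(allyloxy)-3,5-dimethoxybenzaldehyde F6, and NaBH4 in MeOH reduces it to 15, where the route is rejoined (one step longer).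

**Further compounds**
F1 | step 9 | racemic anti adduct (1:1 mixture of 17 and its enantiomer) | COc1cc([C@@H](O)[C@H](C=C)Oc2c(OC)cc(COC(C)=O)cc2OC)ccc1OC(C)=O.COc1cc([C@H](O)[C@@H](C=C)Oc2c(OC)cc(COC(C)=O)cc2OC)ccc1OC(C)=O
F2 | step 9 | (1S,2R)-1-(4-acetoxy-3-methoxyphenyl)-2-[4-(acetoxymethyl)-2,6-dimethoxyphenoxy]but-3-en-1-ol | COc1cc([C@H](O)[C@@H](C=C)Oc2c(OC)cc(COC(C)=O)cc2OC)ccc1OC(C)=O
F3 | step 10 | vicinal diol from dihydroxylation of the vinyl group of 17 (C7/C8 configuration of 17 kept, new carbinol carbon as epimer mixture) | COc1cc([C@@H](O)[C@H](C(O)CO)Oc2c(OC)cc(COC(C)=O)cc2OC)ccc1OC(C)=O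
F4 | step 10 | (2R,3R)-3-(4-acetoxy-3-methoxyphenyl)-2-[4-(acetoxymethyl)-2,6-dimethoxyphenoxy]-3-hydroxypropanal | COc1cc([C@@H](O)[C@H](C=O)Oc2c(OC)cc(COC(C)=O)cc2OC)ccc1OC(C)=O
F5 | step 6 | syringaldehyde (4-hydroxy-3,5-dimethoxybenzaldehyde) | COc1cc(C=O)cc(OC)c1O
F6 | step 6 | 4-(allyloxy)-3,5-dimethoxybenzaldehyde | COc1cc(C=O)cc(OC)c1OCC=C
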